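**Plan**

1. Cuts (ring numbered O1–O2–C3–C4–C5; C3 carries the CH2CO2H arm, C5 the chain C6–C17): the ester C–O bond (last step), the C12=C13 alkene (olefination), then C4–C5 together with O2–C3 of the dioxolane. This leaves a methyl ketone (C5) and methyl 3-methylbut-3-enoate (C3=C4); the ketone goes back to an enone (C7 methyl by conjugate addition) and a cross-metathesis.
2. Enabling feature: in the 1,2-dioxolane ring C5 is a masked methyl-ketone carbon (one peroxide O, three C), C4 is a bare CH2 and C3 is a fully substituted carbon on O2. This is the pattern of a peroxycarbenium ion (C5=O1+–O2Si) joined to the CH2 end of a 1,1-disubstituted alkene, whose tertiary cation (C3) is closed by O2.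
3. Forward: the C5–C12 ketone chain is built first, converted to its silyl peroxyketal, and the only ring is made in one annulation. C12 is then unmasked to the aldehyde, the C13–C17 styrenyl sulfone is joined by olefination, and the ester is hydrolysed.
4. Stereochemistry: C7 (R) from ligand-controlled copper-catalysed conjugate addition of MeMgBr; C5 (R) and C3 (S) (ring methyls trans) from chiral-anion control in the annulation; both alkenes E, from cross-metathesis with styrene (C16=C17) and from Julia–Kocienski olefination (C12=C13).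

Key step: step 5

Remark: for the two catalyst-controlled steps (3 and 5) the ligand or acid enantiomer that gives the drawn configuration is assumed to be chosen after a model run; both antipodes of each are accessible.

**Route**

Step 1
Reactants: 1 hept-6-en-1-ol
Product: 2 tert-butyl(hept-6-en-1-yloxy)diphenylsilane
Conditions: TBDPSCl, imidazole, DMF, 0 °C to rt
Reagents that add atoms: tert-butyl(chloro)diphenylsilane, CC(C)(C)[Si](Cl)(c1ccccc1)c1ccccc1
Why: Silylation of a primary alcohol; the bulky silyl ether should survive the Grignard, peroxidation and acid steps that follow.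

Step 2
Reactants: 2 tert-butyl(hept-6-en-1-yloxy)diphenylsilane; 3 but-3-en-2-one
Product: 4 (3E)-9-(tert-butyldiphenylsilyloxy)non-3-en-2-one
Conditions: second-generation Hoveyda–Grubbs catalyst (3 mol%), 3 (3 equiv), CH2Cl2, 40 °C
Reagents that add atoms: none
Why: Olefin cross-metathesis of a terminal alkene with an electron-poor enone partner should favour the cross product and give the E enone.

Step 3
Reactants: 4 (3E)-9-(tert-butyldiphenylsilyloxy)non-3-en-2-one
Product: 5 (4R)-9-(tert-butyldiphenylsilyloxy)-4-methylnonan-2-one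
Conditions: MeMgBr, CuBr·SMe2 (5 mol%), 1-[2-(diphenylphosphino)ferrocenyl]ethyldicyclohexylphosphine (Josiphos type, 6 mol%), tBuOMe, −75 °C; then aq. NH4Cl
Reagents that add atoms: methylmagnesium bromide, C[Mg]Br
Why: Copper-catalysed asymmetric conjugate addition of a Grignard reagent to a linear enone; the chiral ferrocenyl diphosphine controls the face of methyl delivery and sets the future C7 as R.

Step 4
Reactants: 5 (4R)-9-(tert-butyldiphenylsilyloxy)-4-methylnonan-2-one
Product: 7 triethylsilyl peroxyketal (4R)-9-(tert-butyldiphenylsilyloxy)-2-methoxy-4-methyl-2-(triethylsilylperoxy)nonane, via hydroperoxy ketal 6 (not isolated)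
Conditions: H2O2 (30% aq.), I2 (10 mol%), MeOH, rt; extractive work-up; then Et3SiCl, imidazole, DMF, 0 °C
Reagents that add atoms: hydrogen peroxide, OO; methanol, CO; chlorotriethylsilane, CC[Si](Cl)(CC)CC
Why: Iodine-catalysed hydroperoxyketalisation of a ketone in methanol followed by O-silylation of the hydroperoxide; the ketal carbon forms as both epimers, which does not matter because it is ionised in step 5.

Step 5
Reactants: 7 triethylsilyl peroxyketal (4R)-9-(tert-butyldiphenylsilyloxy)-2-methoxy-4-methyl-2-(triethylsilylperoxy)nonane; 8 methyl 3-methylbut-3-enoate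
Product: 11 methyl 2-[(3S,5R)-5-[(2R)-7-(tert-butyldiphenylsilyloxy)-2-methylheptyl]-3,5-dimethyl-1,2-dioxolan-3-yl]acetate, via peroxycarbenium ion 9 (not isolated), via tertiary C3 carbocation 10 (not isolated)
Conditions: confined chiral imidodiphosphorimidate acid (IDPi type, two 3,3′-diaryl-1,1′-bi-2-naphthol units, N-trifluoromethanesulfonyl groups; 5 mol%), 8 (3 equiv), toluene, −60 °C
Reagents that add atoms: none
Why: Proposed new method: the chiral acid ionises the methoxy group of 7 to give the silylperoxycarbenium ion 9 as a contact ion pair with the imidodiphosphorimidate anion, the CH2 terminus of 8 adds to the carbenium carbon (C4–C5 bond, Markovnikov sense) and the tertiary cation 10 is captured by the silyl-bearing oxygen O2, the Et3Si group passing to the released methanol so that the acid turns over. The closest known reaction types are the SnCl4-promoted, stereorandom annulation of triethylsilyl peroxyketals with 1,1-disubstituted alkenes and the chiral-counteranion-controlled additions of π-nucleophiles to ketal-derived oxocarbenium ions. The dioxolane arises as a stepwise cationic (3+2) union in which the C4–C5 bond joins the two components and a five-membered O2–C3 cation capture completes the ring. C5 is controlled by the anion, which must tell the methyl from the branched CH2 substituent of 9 and expose one face; C3 is controlled in the collapse of the same ion pair, where the CH2CO2Me arm is expected to turn away from the C5 side chain, which gives the trans relation of the two ring methyl groups. The step needs ionisation of OMe and not of OOSiEt3 (the ether oxygen is the more basic), attack by 8 alone (7 carries no other π-nucleophile and the 1,1-disubstituted alkene leads to a tertiary cation) and ring closure ahead of proton loss next to the ester (low temperature and a non-basic anion should favour this). Isomers at C3 or C5 that still form are diastereomers of 11 through the fixed C7 centre and should be removable by chromatography.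

Step 6
Reactants: 11 methyl 2-[(3S,5R)-5-[(2R)-7-(tert-butyldiphenylsilyloxy)-2-methylheptyl]-3,5-dimethyl-1,2-dioxolan-3-yl]acetate
Product: 12 methyl 2-[(3S,5R)-5-[(2R)-7-hydroxy-2-methylheptyl]-3,5-dimethyl-1,2-dioxolan-3-yl]acetate
Conditions: HF·pyridine, pyridine, THF, 0 °C to rt
Reagents that add atoms: none
Why: Fluoride-mediated desilylation under buffered conditions, which should leave the di-tertiary peroxide and the methyl ester untouched.

Step 7
Reactants: 12 methyl 2-[(3S,5R)-5-[(2R)-7-hydroxy-2-methylheptyl]-3,5-dimethyl-1,2-dioxolan-3-yl]acetate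
Product: 13 methyl 2-[(3S,5R)-3,5-dimethyl-5-[(2R)-2-methyl-7-oxoheptyl]-1,2-dioxolan-3-yl]acetate
Conditions: Dess–Martin periodinane, CH2Cl2, 0 °C to rt
Reagents that add atoms: none
Why: Dess–Martin oxidation is neutral and non-reducing, so the O–O bond and the ester should survive.

Step 8
Reactants: 14 pent-4-en-1-ol; 15 styrene
Product: 16 (4E)-5-phenylpent-4-en-1-ol
Conditions: second-generation Grubbs catalyst (2 mol%), 15 (4 equiv), CH2Cl2, 40 °C
Reagents that add atoms: none
Why: Olefin cross-metathesis with styrene in excess; conjugation with the arene should make the E styrenyl alkene (C16=C17) the product.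

Step 9
Reactants: 16 (4E)-5-phenylpent-4-en-1-ol; 17 1-phenyl-1H-tetrazole-5-thiol
Product: 18 1-phenyl-5-{[(4E)-5-phenylpent-4-en-1-yl]sulfanyl}-1H-tetrazole
Conditions: PPh3, DIAD, THF, 0 °C to rt
Reagents that add atoms: none
Why: Mitsunobu thioetherification of a primary alcohol with the acidic tetrazole thiol.

Step 10
Reactants: 18 1-phenyl-5-{[(4E)-5-phenylpent-4-en-1-yl]sulfanyl}-1H-tetrazole
Product: 19 1-phenyl-5-{[(4E)-5-phenylpent-4-en-1-yl]sulfonyl}-1H-tetrazole
Conditions: (NH4)6Mo7O24·4H2O (10 mol%), H2O2 (30% aq.), EtOH, 0 °C to rt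
Reagents that add atoms: hydrogen peroxide, OO
Why: Molybdate-catalysed sulfide-to-sulfone oxidation; sulfur should react far faster than the styrenyl alkene.

Step 11
Reactants: 13 methyl 2-[(3S,5R)-3,5-dimethyl-5-[(2R)-2-methyl-7-oxoheptyl]-1,2-dioxolan-3-yl]acetate; 19 1-phenyl-5-{[(4E)-5-phenylpent-4-en-1-yl]sulfonyl}-1H-tetrazole
Product: 20 methyl 2-[(3S,5R)-3,5-dimethyl-5-[(2R,7E,11E)-2-methyl-12-phenyldodeca-7,11-dien-1-yl]-1,2-dioxolan-3-yl]acetate
Conditions: 19, KN(SiMe3)2, DME, −60 °C; then 13, −60 °C to rt; aq. NH4Cl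
Reagents that add atoms: none
Why: Julia–Kocienski olefination; the pre-formed potassium sulfonyl carbanion adds to the unbranched aldehyde and the adduct collapses by Smiles rearrangement with loss of SO2 and the tetrazolone anion, which should favour the E alkene (C12=C13), while the fully substituted peroxide offers no α-hydrogen for base-induced cleavage.

Step 12
Reactants: 20 methyl 2-[(3S,5R)-3,5-dimethyl-5-[(2R,7E,11E)-2-methyl-12-phenyldodeca-7,11-dien-1-yl]-1,2-dioxolan-3-yl]acetate
Product: 21 2-[(3S,5R)-3,5-dimethyl-5-[(2R,7E,11E)-2-methyl-12-phenyldodeca-7,11-dien-1-yl]-1,2-dioxolan-3-yl]acetic acid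
Conditions: LiOH, THF/MeOH/H2O, 0 °C; then 1 M HCl to pH 3
Reagents that add atoms: lithium hydroxide, [Li+].[OH-]
Why: Saponification of a methyl ester; both peroxide carbons are fully substituted, so base-induced peroxide fragmentation is excluded, and the cold conditions should limit β-elimination.

**Compound list**

1 | hept-6-en-1-ol | C=CCCCCCO | starting material
2 | tert-butyl(hept-6-en-1-yloxy)diphenylsilane | C=CCCCCCO[Si](c1ccccc1)(c1ccccc1)C(C)(C)C | intermediate
3 | but-3-en-2-one | CC(=O)C=C | starting material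
4 | (3E)-9-(tert-butyldiphenylsilyloxy)non-3-en-2-one | CC(=O)/C=C/CCCCCO[Si](c1ccccc1)(c1ccccc1)C(C)(C)C | intermediate
5 | (4R)-9-(tert-butyldiphenylsilyloxy)-4-methylnonan-2-one | C[C@H](CCCCCO[Si](c1ccccc1)(c1ccccc1)C(C)(C)C)CC(C)=O | intermediate
6 | (4R)-9-(tert-butyldiphenylsilyloxy)-2-methoxy-4-methylnonan-2-yl hydroperoxide (C2 epimers; not isolated) | C[C@H](CCCCCO[Si](c1ccccc1)(c1ccccc1)C(C)(C)C)CC(C)(OC)OO | intermediate
7 | (4R)-9-(tert-butyldiphenylsilyloxy)-2-methoxy-4-methyl-2-(triethylsilylperoxy)nonane (C2 epimers) | C[C@H](CCCCCO[Si](c1ccccc1)(c1ccccc1)C(C)(C)C)CC(C)(OC)OO[Si](CC)(CC)CC | intermediate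
8 | methyl 3-methylbut-3-enoate | C=C(C)CC(=O)OC | starting material
9 | [(4R)-9-(tert-butyldiphenylsilyloxy)-4-methylnonan-2-ylidene](triethylsilyloxy)oxonium, the peroxycarbenium ion paired with the chiral anion (not isolated) | C[C@H](CCCCCO[Si](c1ccccc1)(c1ccccc1)C(C)(C)C)CC(C)=[O+]O[Si](CC)(CC)CC | intermediate
10 | tertiary C3 carbocation formed after C4–C5 bond formation, C5 of R series as in 11 (not isolated) | C[C@H](CCCCCO[Si](c1ccccc1)(c1ccccc1)C(C)(C)C)C[C@](C)(C[C+](C)CC(=O)OC)OO[Si](CC)(CC)CC | intermediate
11 | methyl 2-[(3S,5R)-5-[(2R)-7-(tert-butyldiphenylsilyloxy)-2-methylheptyl]-3,5-dimethyl-1,2-dioxolan-3-yl]acetate | C[C@H](CCCCCO[Si](c1ccccc1)(c1ccccc1)C(C)(C)C)C[C@]1(C)C[C@@](C)(CC(=O)OC)OO1 | intermediate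
12 | methyl 2-[(3S,5R)-5-[(2R)-7-hydroxy-2-methylheptyl]-3,5-dimethyl-1,2-dioxolan-3-yl]acetate | C[C@H](CCCCCO)C[C@]1(C)C[C@@](C)(CC(=O)OC)OO1 | intermediate
13 | methyl 2-[(3S,5R)-3,5-dimethyl-5-[(2R)-2-methyl-7-oxoheptyl]-1,2-dioxolan-3-yl]acetate | C[C@H](CCCCC=O)C[C@]1(C)C[C@@](C)(CC(=O)OC)OO1 | intermediate
14 | pent-4-en-1-ol | C=CCCCO | starting material
15 | styrene | C=Cc1ccccc1 | starting material
16 | (4E)-5-phenylpent-4-en-1-ol | OCCC/C=C/c1ccccc1 | intermediate
17 | 1-phenyl-1H-tetrazole-5-thiol | Sc1nnnn1-c1ccccc1 | starting material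
18 | 1-phenyl-5-{[(4E)-5-phenylpent-4-en-1-yl]sulfanyl}-1H-tetrazole | C(CC/C=C/c1ccccc1)Sc1nnnn1-c1ccccc1 | intermediate
19 | 1-phenyl-5-{[(4E)-5-phenylpent-4-en-1-yl]sulfonyl}-1H-tetrazole | O=S(=O)(CCC/C=C/c1ccccc1)c1nnnn1-c1ccccc1 | intermediate
20 | methyl 2-[(3S,5R)-3,5-dimethyl-5-[(2R,7E,11E)-2-methyl-12-phenyldodeca-7,11-dien-1-yl]-1,2-dioxolan-3-yl]acetate | C[C@H](CCCC/C=C/CC/C=C/c1ccccc1)C[C@]1(C)C[C@@](C)(CC(=O)OC)OO1 | intermediate
21 | 2-[(3S,5R)-3,5-dimethyl-5-[(2R,7E,11E)-2-methyl-12-phenyldodeca-7,11-dien-1-yl]-1,2-dioxolan-3-yl]acetic acid | C[C@H](CCCC/C=C/CC/C=C/c1ccccc1)C[C@]1(C)C[C@@](C)(CC(=O)O)OO1 | target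

**Summary**

Total step count: 12.
Longest linear sequence: 9 steps (steps 1 to 7, then 11 and 12); steps 8 to 10 form the sulfone branch.

Steps most likely to fail:

Step 5 (proposed new method). The ion pair may discriminate the two faces of the peroxycarbenium ion poorly, so that control at C5 and C3 is lost. The C3 cation may also lose a proton before the ring closes, or the peroxide oxygens may arrest the acid. The fallback is stepwise, uses known reaction types and sets out from 7. Its peroxycarbenium ion is generated with catalytic Me3SiOSO2CF3 in CH2Cl2 at −78 °C and trapped at the γ-carbon of the silyl dienolate 1-methoxy-3-methyl-1-(trimethylsilyloxy)buta-1,3-diene F1 (made from methyl 3-methylbut-2-enoate with LiN(iPr)2 and Me3SiCl). This vinylogous Mukaiyama addition forms the C4–C5 bond and should give methyl (2E,7R)-12-(tert-butyldiphenylsilyloxy)-3,5,7-trimethyl-5-(triethylsilylperoxy)dodec-2-enoate F2. HF·pyridine then removes both silyl groups to give methyl (2E,7R)-5-hydroperoxy-12-hydroxy-3,5,7-trimethyldodec-2-enoate F3. Et2NH in CF3CH2OH should close the ring by intramolecular conjugate addition of the hydroperoxide (O2–C3 bond). This fallback has no control at C5 or C3; the four isomers are diastereomers because of C7, and the (3S,5R) isomer is separated by chromatography, at a cost in material. The route is rejoined at 12.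

Step 11. The elimination stage may give incomplete E selectivity, and the sulfonyl carbanion may enolise the ester, which would open the dioxolane by β-elimination. The fallback sets out from 13 and fixes the geometry by stereospecific steps. Ohira–Bestmann homologation (dimethyl (1-diazo-2-oxopropyl)phosphonate, K2CO3, MeOH) should give the terminal alkyne methyl 2-[(3S,5R)-3,5-dimethyl-5-[(2R)-2-methyloct-7-yn-1-yl]-1,2-dioxolan-3-yl]acetate F4. Syn hydrozirconation with Cp2Zr(H)Cl followed by I2 gives the vinyl iodide methyl 2-[(3S,5R)-5-[(2R,7E)-8-iodo-2-methyloct-7-en-1-yl]-3,5-dimethyl-1,2-dioxolan-3-yl]acetate F5. A B-alkyl Suzuki–Miyaura coupling (PdCl2(dppf), Cs2CO3, DMF/THF/H2O, rt) with 9-[(3E)-4-phenylbut-3-en-1-yl]-9-borabicyclo[3.3.1]nonane F6, obtained from 9-borabicyclo[3.3.1]nonane and commercial (E)-1-phenylbuta-1,3-diene, forms the C13–C14 bond with retention of both alkene geometries. The route is rejoined at 20.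

Step 4. The ketone may be over-peroxidised to the geminal dihydroperoxide and its condensation products, and iodine in methanol may remove the silyl ether. The fallback sets out from 5. Wittig methylenation (Ph3PCH3Br, KOtBu, THF) gives tert-butyl{[(6R)-6,8-dimethylnon-8-en-1-yl]oxy}diphenylsilane F7. Ozonolysis in MeOH/CH2Cl2 at −78 °C cleaves the alkene, and methanol traps the disubstituted carbonyl oxide as the hydroperoxy ketal. The route is rejoined at 6, which is silylated as in step 4 to give 7.

**Further compounds**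

F1 | step 5 | 1-methoxy-3-methyl-1-(trimethylsilyloxy)buta-1,3-diene | C=C(C)C=C(OC)O[Si](C)(C)C
F2 | step 5 | methyl (2E,7R)-12-(tert-butyldiphenylsilyloxy)-3,5,7-trimethyl-5-(triethylsilylperoxy)dodec-2-enoate (C5 epimers) | C[C@H](CCCCCO[Si](c1ccccc1)(c1ccccc1)C(C)(C)C)CC(C)(C/C(C)=C/C(=O)OC)OO[Si](CC)(CC)CC
F3 | step 5 | methyl (2E,7R)-5-hydroperoxy-12-hydroxy-3,5,7-trimethyldodec-2-enoate (C5 epimers) | C[C@H](CCCCCO)CC(C)(C/C(C)=C/C(=O)OC)OO
F4 | step 11 | methyl 2-[(3S,5R)-3,5-dimethyl-5-[(2R)-2-methyloct-7-yn-1-yl]-1,2-dioxolan-3-yl]acetate | C[C@H](CCCCC#C)C[C@]1(C)C[C@@](C)(CC(=O)OC)OO1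
F5 | step 11 | methyl 2-[(3S,5R)-5-[(2R,7E)-8-iodo-2-methyloct-7-en-1-yl]-3,5-dimethyl-1,2-dioxolan-3-yl]acetate | C[C@H](CCCC/C=C/I)C[C@]1(C)C[C@@](C)(CC(=O)OC)OO1
F6 | step 11 | 9-[(3E)-4-phenylbut-3-en-1-yl]-9-borabicyclo[3.3.1]nonane | C1CCC2CCCC1B2CC/C=C/c1ccccc1
F7 | step 4 | tert-butyl{[(6R)-6,8-dimethylnon-8-en-1-yl]oxy}diphenylsilane | C[C@H](CCCCCO[Si](c1ccccc1)(c1ccccc1)C(C)(C)C)CC(C)=C
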